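## Retrosynthetic overview

1. Target ⇐ hydrogenolysis of three benzyl ethers ⇐ bis-O-sulfation of a tribenzyl diaryl ether diol in which only the two hydroxyls to be sulfated are free.
2. Diol ⇐ Baeyer–Villiger oxidation and methanolysis of a diaryl ether aldehyde: the CHO is the masked 4-OH of ring B, a pivalate is the masked OH of ring A.
3. Key disconnection: the diaryl ether C–O bond, since every C–C bond of the target lies inside a benzene ring that is bought intact. It is made with reversed polarity: ring A, normally a nucleophile, serves as an aryl cation equivalent (an aryl(trimethoxyphenyl)iodonium salt) and is joined to the 4-phenoxide of unprotected 3,4,5-trihydroxybenzaldehyde.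
4. Iodonium salt ⇐ 5-iodoresorcinol by mono-benzylation, pivaloylation and oxidation at iodine.
5. Ring order: no ring is formed; ring A comes from 5-iodoresorcinol and ring B from 3,4,5-trihydroxybenzaldehyde.

Assumption: the target has no stereocentre (it is achiral, so no enantiomer question arises) and is drawn as the free bis(hydrogen sulfate), which is liberated from its disodium salt in the last step and is best stored as that salt.

## Route

Step 1
Reactants: 1 5-iodobenzene-1,3-diol (5-iodoresorcinol)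
Product: 2 3-(benzyloxy)-5-iodophenol
Conditions: BnBr (1.0 equiv), K2CO3 (1.0 equiv), acetone, reflux; chromatography, recovered 1 recycled
Reagents that add atoms: benzyl bromide, BrCc1ccccc1
Why: Williamson ether synthesis on a symmetric diol, where one equivalent of BnBr gives the mono-ether as the main (statistical, about 45–50%) product, separable from recyclable 1 and the bis-ether, and this single step breaks the symmetry of ring A.

Step 2
Reactants: 2 3-(benzyloxy)-5-iodophenol
Product: 3 3-(benzyloxy)-5-iodophenyl pivalate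
Conditions: PivCl (1.2 equiv), Et3N (1.5 equiv), DMAP (5 mol%), CH2Cl2, 0 °C to rt
Reagents that add atoms: pivaloyl chloride, CC(C)(C)C(=O)Cl
Why: DMAP-catalysed O-acylation (nucleophilic catalysis), in which the pivalate masks the hydroxyl that will later carry the sulfate, tolerates the oxidising, acidic and weakly basic steps ahead, and is removed together with the formate in step 5.

Step 3
Reactants: 3 3-(benzyloxy)-5-iodophenyl pivalate
Product: 5 [3-(benzyloxy)-5-(pivaloyloxy)phenyl](2,4,6-trimethoxyphenyl)iodonium 4-methylbenzenesulfonate, via hydroxy(tosyloxy)iodoarene 4 (not isolated)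
Conditions: mCPBA (1.05 equiv), TsOH·H2O (1.05 equiv), MeCN, 55 °C, 30 min; then 1,3,5-trimethoxybenzene (1.05 equiv), 55 °C to rt; precipitation with Et2O
Reagents that add atoms: p-toluenesulfonic acid monohydrate, Cc1ccc(S(=O)(=O)O)cc1.O; 1,3,5-trimethoxybenzene, COc1cc(OC)cc(OC)c1
Why: Koser-type oxidation of the aryl iodide to the aryl-λ3-iodane 4 (mCPBA supplies the oxygen, which is lost again as water) followed by electrophilic aromatic substitution of 1,3,5-trimethoxybenzene at iodine(III) (one-pot diaryliodonium salt synthesis), which turns the ring A carbon into an aryl cation equivalent carrying a non-transferable trimethoxyphenyl ligand.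

Step 4
Reactants: 5 [3-(benzyloxy)-5-(pivaloyloxy)phenyl](2,4,6-trimethoxyphenyl)iodonium 4-methylbenzenesulfonate; 6 3,4,5-trihydroxybenzaldehyde
Product: 8 3-(benzyloxy)-5-[2,6-bis(benzyloxy)-4-formylphenoxy]phenyl pivalate, via dihydroxy diaryl ether aldehyde 7 (not isolated)
Conditions: 6 (1.2 equiv), NaHCO3 (1.2 equiv), degassed DMF, N2, dark, 40 °C; then K2CO3 (4 equiv), BnBr (3.2 equiv), 50 °C
Reagents that add atoms: benzyl bromide, BrCc1ccccc1
Why: Proposed new method: metal-free O-arylation of a phenoxide by a diaryl-λ3-iodane (ligand exchange at iodine, then ligand coupling) applied site-selectively to an unprotected triol, where NaHCO3 ionises only the 4-OH (para to CHO, pKa about 7.5 against about 9–10 for the 3- and 5-OH), the ring A carbon that is a nucleophile in all normal phloroglucinol chemistry reacts as an aryl cation equivalent so that two nucleophilic centres are joined, the electron-rich trimethoxyphenyl ligand is not transferred, and the two remaining hydroxyls are benzylated in the same pot (Williamson ether synthesis); the closest known reactions are the O-arylation of hindered and electron-poor phenols with aryl(trimethoxyphenyl)iodonium salts and the bicarbonate-controlled 4-O-alkylation of 3,4-dihydroxybenzaldehyde and gallates.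

Step 5
Reactants: 8 3-(benzyloxy)-5-[2,6-bis(benzyloxy)-4-formylphenoxy]phenyl pivalate
Product: 10 3-(benzyloxy)-5-[2,6-bis(benzyloxy)-4-hydroxyphenoxy]phenol, via aryl formate 9 (not isolated)
Conditions: mCPBA (1.4 equiv), CH2Cl2, 0 °C to rt; aq. Na2S2O3 wash, crude taken on; NaOMe (4 equiv), MeOH/THF, 0 °C to rt, under N2; AcOH quench
Reagents that add atoms: 3-chloroperoxybenzoic acid (mCPBA), OOC(=O)c1cccc(Cl)c1
Why: Baeyer–Villiger (Dakin-type) oxidation, in which the electron-rich aryl group with a para oxygen donor migrates in the Criegee intermediate to give formate 9, followed by base-mediated transesterification (methanolysis) of the formate and the aryl pivalate, which frees exactly the two hydroxyls to be sulfated while the three benzyl ethers stay.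

Step 6
Reactants: 10 3-(benzyloxy)-5-[2,6-bis(benzyloxy)-4-hydroxyphenoxy]phenol
Product: 12 disodium 3-(benzyloxy)-5-[2,6-bis(benzyloxy)-4-(sulfonatooxy)phenoxy]phenyl sulfate, via bis(pyridinium) bis-sulfate 11 (not isolated)
Conditions: SO3·pyridine (6 equiv), pyridine, 45 °C; then 1 M NaOH to pH 8; C18 chromatography (H2O/MeOH)
Reagents that add atoms: sulfur trioxide–pyridine complex, [O-]S(=O)(=O)[n+]1ccccc1; sodium hydroxide, [Na+].[OH-]
Why: O-sulfonation of phenols with a sulfur trioxide–amine complex, in which only the two unhindered free hydroxyls can react, the benzyl ethers and the diaryl ether are inert, and neutralisation gives the stable disodium salt.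

Step 7
Reactants: 12 disodium 3-(benzyloxy)-5-[2,6-bis(benzyloxy)-4-(sulfonatooxy)phenoxy]phenyl sulfate
Product: 14 3-[2,6-dihydroxy-4-(sulfooxy)phenoxy]-5-hydroxyphenyl hydrogen sulfate (target), via disodium salt 13 (not isolated)
Conditions: H2 (1 atm), 10% Pd/C, MeOH/H2O 4:1, rt; filtration; 1 M HCl (2.0 equiv), 0 °C; C18 desalting, lyophilisation
Reagents that add atoms: none
Why: Catalytic hydrogenolysis of benzyl ethers, to which aryl sulfate monoester salts and the diaryl ether are inert, followed by cold protonation of salt 13 to the free acid.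

## Compound list

1 | 5-iodobenzene-1,3-diol | Oc1cc(O)cc(I)c1 | starting material
2 | 3-(benzyloxy)-5-iodophenol | Oc1cc(I)cc(OCc2ccccc2)c1 | intermediate
3 | 3-(benzyloxy)-5-iodophenyl pivalate | CC(C)(C)C(=O)Oc1cc(I)cc(OCc2ccccc2)c1 | intermediate
4 | 3-(benzyloxy)-5-[hydroxy(tosyloxy)-λ3-iodanyl]phenyl pivalate | CC(C)(C)C(=O)Oc1cc(OCc2ccccc2)cc(I(O)OS(=O)(=O)c2ccc(C)cc2)c1 | intermediate
5 | [3-(benzyloxy)-5-(pivaloyloxy)phenyl](2,4,6-trimethoxyphenyl)iodonium 4-methylbenzenesulfonate | CC(C)(C)C(=O)Oc1cc(OCc2ccccc2)cc([I+]c2c(OC)cc(OC)cc2OC)c1.Cc1ccc(S(=O)(=O)[O-])cc1 | intermediate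
6 | 3,4,5-trihydroxybenzaldehyde | O=Cc1cc(O)c(O)c(O)c1 | starting material
7 | 3-(benzyloxy)-5-(4-formyl-2,6-dihydroxyphenoxy)phenyl pivalate | CC(C)(C)C(=O)Oc1cc(OCc2ccccc2)cc(Oc2c(O)cc(C=O)cc2O)c1 | intermediate
8 | 3-(benzyloxy)-5-[2,6-bis(benzyloxy)-4-formylphenoxy]phenyl pivalate | CC(C)(C)C(=O)Oc1cc(OCc2ccccc2)cc(Oc2c(OCc3ccccc3)cc(C=O)cc2OCc2ccccc2)c1 | intermediate
9 | 3-(benzyloxy)-5-[2,6-bis(benzyloxy)-4-(formyloxy)phenoxy]phenyl pivalate | CC(C)(C)C(=O)Oc1cc(OCc2ccccc2)cc(Oc2c(OCc3ccccc3)cc(OC=O)cc2OCc2ccccc2)c1 | intermediate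
10 | 3-(benzyloxy)-5-[2,6-bis(benzyloxy)-4-hydroxyphenoxy]phenol | Oc1cc(OCc2ccccc2)cc(Oc2c(OCc3ccccc3)cc(O)cc2OCc2ccccc2)c1 | intermediate
11 | bis(pyridinium) 3-(benzyloxy)-5-[2,6-bis(benzyloxy)-4-(sulfonatooxy)phenoxy]phenyl sulfate | [O-]S(=O)(=O)Oc1cc(OCc2ccccc2)cc(Oc2c(OCc3ccccc3)cc(OS(=O)(=O)[O-])cc2OCc2ccccc2)c1.c1cc[nH+]cc1.c1cc[nH+]cc1 | intermediate
12 | disodium 3-(benzyloxy)-5-[2,6-bis(benzyloxy)-4-(sulfonatooxy)phenoxy]phenyl sulfate | [Na+].[Na+].[O-]S(=O)(=O)Oc1cc(OCc2ccccc2)cc(Oc2c(OCc3ccccc3)cc(OS(=O)(=O)[O-])cc2OCc2ccccc2)c1 | intermediate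
13 | disodium 3-[2,6-dihydroxy-4-(sulfonatooxy)phenoxy]-5-hydroxyphenyl sulfate | [Na+].[Na+].[O-]S(=O)(=O)Oc1cc(O)cc(Oc2c(O)cc(OS(=O)(=O)[O-])cc2O)c1 | intermediate
14 | 3-[2,6-dihydroxy-4-(sulfooxy)phenoxy]-5-hydroxyphenyl hydrogen sulfate (CNP0460023.0) | O=S(=O)(O)Oc1cc(O)cc(Oc2c(O)cc(OS(=O)(=O)O)cc2O)c1 | target

## Step count and risks

Total step count: 7. Longest linear sequence: 7 steps (1 → 2 → 3 → 5 → 8 → 10 → 12 → 14); 6 is used as purchased.

Steps most likely to fail:

Step 4 (highest risk). The unprotected pyrogallol unit of 6 may be oxidised by, or chelate, the iodine(III) reagent, and some 3-O-arylation or double arylation may occur. Fallback: protect first, then arylate a single, unambiguous phenoxide. It sets out from 6 and comes back at 8. Compound 6 is O-allylated at the acidic 4-OH (allyl bromide 1.05 equiv, NaHCO3, DMF, 40 °C; an SN2 reaction whose 4-O selectivity is documented) to give 4-(allyloxy)-3,5-dihydroxybenzaldehyde F1. The two remaining hydroxyls are benzylated (BnBr, K2CO3, DMF) to 4-(allyloxy)-3,5-bis(benzyloxy)benzaldehyde F2. The allyl group is removed (Pd(PPh3)4 cat., morpholine, THF) to give 3,5-bis(benzyloxy)-4-hydroxybenzaldehyde F3. F3 is then O-arylated with 5 (K2CO3, MeCN, 50 °C) to give 8.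

Step 5. The peracid may attack the very electron-rich ring A or give the benzoic acid in place of the formate. Fallback: drop the aldehyde as a masked phenol and bring in ring B as a preformed, mono-protected hydroquinone. It sets out from 5 and comes back at 10. Commercial 3,5-bis(benzyloxy)phenol F4 is oxidised (Fremy's salt, KH2PO4, acetone/H2O) to 2,6-bis(benzyloxy)cyclohexa-2,5-diene-1,4-dione F5. F5 is reduced (Na2S2O4, EtOAc/H2O) to 2,6-bis(benzyloxy)benzene-1,4-diol F6. F6 is acylated at the unhindered 4-OH (PivCl 1.0 equiv, pyridine, CH2Cl2, −20 °C) to 3,5-bis(benzyloxy)-4-hydroxyphenyl pivalate F7. F7 is O-arylated with 5 (K2CO3, MeCN, 50 °C) to 3-(benzyloxy)-5-[2,6-bis(benzyloxy)-4-(pivaloyloxy)phenoxy]phenyl pivalate F8. F8 is methanolysed (NaOMe, MeOH/THF, then AcOH) to give 10.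

Step 6. Bis-sulfation may stop at the mono-sulfate, and the amphiphilic salt may lose sulfate during purification. Fallback: install both sulfates as neutral, chromatographable protected diesters. It sets out from 10 and comes back at 12. Compound 10 with 2,2,2-trichloroethyl chlorosulfate (2.4 equiv, Et3N, DMAP, THF, 0 °C to rt) gives 3-(benzyloxy)-5-{2,6-bis(benzyloxy)-4-[(2,2,2-trichloroethoxy)sulfonyloxy]phenoxy}phenyl 2,2,2-trichloroethyl sulfate F9, purified on silica. Zinc dust and ammonium formate in MeOH at rt remove both trichloroethyl groups by reductive elimination and leave the benzyl ethers, giving diammonium 3-(benzyloxy)-5-[2,6-bis(benzyloxy)-4-(sulfonatooxy)phenoxy]phenyl sulfate F10. NaOH (2.0 equiv) and evaporation convert F10 into 12.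

## Further compounds

F1 | step 4 | 4-(allyloxy)-3,5-dihydroxybenzaldehyde | O=Cc1cc(O)c(OCC=C)c(O)c1
F2 | step 4 | 4-(allyloxy)-3,5-bis(benzyloxy)benzaldehyde | O=Cc1cc(OCc2ccccc2)c(OCC=C)c(OCc2ccccc2)c1
F3 | step 4 | 3,5-bis(benzyloxy)-4-hydroxybenzaldehyde | O=Cc1cc(OCc2ccccc2)c(O)c(OCc2ccccc2)c1
F4 | step 5 | 3,5-bis(benzyloxy)phenol | Oc1cc(OCc2ccccc2)cc(OCc2ccccc2)c1
F5 | step 5 | 2,6-bis(benzyloxy)cyclohexa-2,5-diene-1,4-dione | O=C1C(OCc2ccccc2)=CC(=O)C=C1OCc1ccccc1
F6 | step 5 | 2,6-bis(benzyloxy)benzene-1,4-diol | Oc1cc(OCc2ccccc2)c(O)c(OCc2ccccc2)c1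
F7 | step 5 | 3,5-bis(benzyloxy)-4-hydroxyphenyl pivalate | CC(C)(C)C(=O)Oc1cc(OCc2ccccc2)c(O)c(OCc2ccccc2)c1
F8 | step 5 | 3-(benzyloxy)-5-[2,6-bis(benzyloxy)-4-(pivaloyloxy)phenoxy]phenyl pivalate | CC(C)(C)C(=O)Oc1cc(OCc2ccccc2)cc(Oc2c(OCc3ccccc3)cc(OC(=O)C(C)(C)C)cc2OCc2ccccc2)c1
F9 | step 6 | 3-(benzyloxy)-5-{2,6-bis(benzyloxy)-4-[(2,2,2-trichloroethoxy)sulfonyloxy]phenoxy}phenyl 2,2,2-trichloroethyl sulfate | ClC(Cl)(Cl)COS(=O)(=O)Oc1cc(OCc2ccccc2)cc(Oc2c(OCc3ccccc3)cc(OS(=O)(=O)OCC(Cl)(Cl)Cl)cc2OCc2ccccc2)c1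
F10 | step 6 | diammonium 3-(benzyloxy)-5-[2,6-bis(benzyloxy)-4-(sulfonatooxy)phenoxy]phenyl sulfate | [NH4+].[NH4+].[O-]S(=O)(=O)Oc1cc(OCc2ccccc2)cc(Oc2c(OCc3ccccc3)cc(OS(=O)(=O)[O-])cc2OCc2ccccc2)c1
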